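**Plan**

1. Retrosynthesis: first the four acetal-type oxygen protecting groups are removed, then ring C is cut at two bonds at once, aryl C8a–O1 and aryl C4a–C4(=O), which leaves a ring A aryne and a 3-aryl-2,3-dioxygenated propanoyl unit. That unit is cut at C2–C3 (glycolate aldol), and ring B at its aryl–geranyl bond.
2. Enabling feature: ring A is a phloroglucinol nucleus whose C5 oxygen flanks the C4a–C8a bond and whose C6 methyl is para to C8a. An aryne across C4a–C8a is therefore a 3-alkoxyaryne that takes an oxygen nucleophile at C8a and an acyl group at C4a. Its precursor phenol has a mirror plane through C6 and C8a, so only the 6-methyl pattern can arise.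
3. Forward: the ring B aldehyde (C-geranylation, protection) and the ring A ortho-silylaryl triflate (from 2-methylresorcinol by C–H borylation/oxidation, bromination, retro-Brook/triflation) are made separately. The aldol joins ring B to the glycolate, the aryne annulation closes ring C onto ring A, and acid removes all helpers.
4. Stereochemistry: C3 comes from the (5S,6S)-butane-2,3-diacetal glycolate (enolate attacked anti to the axial methoxy group), and C2 from the chair transition state of the ring-locked E-enolate (anti aldol). Both are carried through ring closure, 2,3-trans is also the thermodynamic arrangement, and the E-alkene comes with geranyl bromide.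
5. The dioxanone is chiral auxiliary, O3 protecting group and acyl donor in one; it is opened in the key step and its remnant leaves in the last step.

Key step: step 8

Assumption: (5S,6S)-5,6-dimethoxy-5,6-dimethyl-1,4-dioxan-2-one (13) is taken as a purchasable reagent, and its enolate is taken to react by the usual model (attack anti to the axial methoxy group, closed chair with the aldehyde).
Remark: flavanone numbering (O1, C2, C3, C4, C4a, C5 to C8, C8a) is used for the target; geranyl = (2E)-3,7-dimethylocta-2,6-dien-1-yl.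

**Route**

Step 1
Reactants: 1 4-hydroxybenzaldehyde; 2 geranyl bromide
Product: 3 3-[(2E)-3,7-dimethylocta-2,6-dien-1-yl]-4-hydroxybenzaldehyde
Conditions: KOH (1.1 equiv), H2O, rt, 2 added slowly
Reagents that add atoms: none
Why: Ortho C-alkylation of the phenoxide (phenolate C-allylation by SN2 at the primary allylic bromide, alkene geometry untouched) should work because the para position is blocked and water solvates the phenoxide oxygen, the O-geranyl ether being removed by chromatography.

Step 2
Reactants: 3 3-geranyl-4-hydroxybenzaldehyde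
Product: 4 3-[(2E)-3,7-dimethylocta-2,6-dien-1-yl]-4-(methoxymethoxy)benzaldehyde
Conditions: MeOCH2Cl, iPr2NEt, CH2Cl2, 0 °C to rt
Reagents that add atoms: chloromethyl methyl ether COCCl
Why: O-Alkylation of the phenol to its methoxymethyl acetal gives a group that should survive the enolate and fluoride steps and keeps the phenol next to the geranyl chain masked.

Step 3
Reactants: 5 2-methylresorcinol
Product: 6 1,3-bis(methoxymethoxy)-2-methylbenzene
Conditions: MeOCH2Cl (2.5 equiv), iPr2NEt, CH2Cl2, 0 °C to rt
Reagents that add atoms: chloromethyl methyl ether COCCl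
Why: Double O-alkylation of the two equivalent phenols (acetal protection) should be clean and keeps the arene symmetrical.

Step 4
Reactants: 6 1,3-bis(methoxymethoxy)-2-methylbenzene
Product: 8 3,5-bis(methoxymethoxy)-4-methylphenol, via arylboronate 7 (not isolated)
Conditions: [Ir(OMe)(cod)]2 (1.5 mol %), 4,4'-di-tert-butyl-2,2'-bipyridine (3 mol %), B2pin2 (0.55 equiv), THF, 80 °C; then aq. NaOH, H2O2, 0 °C to rt
Reagents that add atoms: hydrogen peroxide OO; bis(pinacolato)diboron CC1(C)OB(OC1(C)C)B1OC(C)(C)C(C)(C)O1 (its boron stays only in 7)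
Why: Sterically governed iridium-catalysed aromatic C–H borylation should reach only the one ring carbon without an ortho substituent, and basic peroxide oxidation of the C–B bond in the same flask then puts the hydroxyl at that carbon.

Step 5
Reactants: 8 3,5-bis(methoxymethoxy)-4-methylphenol
Product: 9 2-bromo-3,5-bis(methoxymethoxy)-4-methylphenol
Conditions: N-bromosuccinimide (1.0 equiv), MeCN, −40 to 0 °C
Reagents that add atoms: N-bromosuccinimide O=C1CCC(=O)N1Br
Why: Electrophilic aromatic bromination ortho to the free hydroxyl should give a single monobromide because the two open ring positions are mirror images, with one equivalent of reagent at low temperature limiting dibromination.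

Step 6
Reactants: 9 2-bromo-3,5-bis(methoxymethoxy)-4-methylphenol
Product: 12 3,5-bis(methoxymethoxy)-4-methyl-2-(trimethylsilyl)phenyl trifluoromethanesulfonate, via silyl ether 10 (not isolated), via lithium phenoxide 11 (not isolated)
Conditions: HN(SiMe3)2, THF, 65 °C, then evaporation; n-BuLi (1.1 equiv), THF, −78 °C; (CF3SO2)2O (1.2 equiv), −78 to 0 °C
Reagents that add atoms: hexamethyldisilazane C[Si](C)(C)N[Si](C)(C)C; trifluoromethanesulfonic anhydride O=S(=O)(OS(=O)(=O)C(F)(F)F)C(F)(F)F
Why: O-Silylation, bromine–lithium exchange and 1,3 oxygen-to-carbon silyl shift (retro-Brook rearrangement) should give the ortho-silyl phenoxide, which is triflated in the same flask, the standard entry to ortho-silylaryl triflates as fluoride-triggered aryne precursors.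

Step 7
Reactants: 4 3-geranyl-4-(methoxymethoxy)benzaldehyde; 13 (5S,6S)-5,6-dimethoxy-5,6-dimethyl-1,4-dioxan-2-one
Product: 15 (3R,5S,6S)-3-[(R)-{3-[(2E)-3,7-dimethylocta-2,6-dien-1-yl]-4-(methoxymethoxy)phenyl}(trimethylsilyloxy)methyl]-5,6-dimethoxy-5,6-dimethyl-1,4-dioxan-2-one, via lithium aldolate 14 (not isolated)
Conditions: 13 (1.15 equiv), LiN(SiMe3)2 (1.1 equiv), THF, −78 °C; then 4, −78 °C; then Me3SiCl (2 equiv), −78 to −40 °C; pH 7 buffer
Reagents that add atoms: chlorotrimethylsilane C[Si](C)(C)Cl
Why: In this lithium enolate aldol addition the ring fixes the E(O)-enolate, so the closed Zimmerman–Traxler chair with the aryl group equatorial should give the anti adduct (carbinol R), the aldehyde should add to the enolate face opposite the axial methoxy group at C5 (new C3 R), and silylation of the aldolate at low temperature blocks retro-aldol and stores the alkoxide for step 8.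

Step 8
Reactants: 15 silyl ether of the aldol adduct; 12 3,5-bis(methoxymethoxy)-4-methyl-2-(trimethylsilyl)phenyl trifluoromethanesulfonate
Product: 18 (2R,3R)-2-{3-[(2E)-3,7-dimethylocta-2,6-dien-1-yl]-4-(methoxymethoxy)phenyl}-3-{[(2S)-2-methoxy-3-oxobutan-2-yl]oxy}-5,7-bis(methoxymethoxy)-6-methyl-2,3-dihydro-4H-chromen-4-one, via aryne 16 (not isolated), via hemiketal alkoxide 17 (not isolated)
Conditions: 12 (2 equiv), CsF (5 equiv), 18-crown-6 (0.5 equiv), THF, 0 °C to rt; pH 7 buffer
Reagents that add atoms: none
Why: Proposed new method: fluoride strips both trimethylsilyl groups, so the benzylic alkoxide of 15 arises with no O–H in the flask while 12 loses triflate to give aryne 16; the alkoxide adds to the aryne carbon that becomes C8a, and the aryl anion left at the future C4a attacks the dioxanone carbonyl, whose ring oxygen leaves as hemiketal alkoxide 17, which sheds methoxide to give 18. The closest known reaction type is the fluoride-mediated annulation of arynes with methyl salicylates to xanthones (phenoxide addition, then intramolecular acyl capture of the aryl anion), together with aryne insertion into the N–C(O) bond of beta-lactams; an aliphatic alkoxide with a lactone acceptor has not been shown. Ring C closes by 6-exo-trig attack of the aryl anion on the lactone carbonyl after the intermolecular C–O bond has formed. No stereocenter is created: C2 and C3 come unchanged from 15, and 2,3-trans is also the thermodynamic arrangement should C3 enolise. The step needs regioselective addition to the aryne, secured by the oxygen at the future C5, which makes 16 a 3-alkoxyaryne attacked at the remote carbon so that the anion sits next to that oxygen, and by the mirror plane of 8, which allows only one aryne. It also needs acyl capture to outrun protonation, retro-aldol cleavage and ene reaction with the geranyl alkenes, for which the silyl-masked alkoxide, the aprotic medium and the excess of 12 are chosen.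

Step 9
Reactants: 18 protected dihydroflavonol
Product: 19 (2R,3R)-2-{3-[(2E)-3,7-dimethylocta-2,6-dien-1-yl]-4-hydroxyphenyl}-3,5,7-trihydroxy-6-methyl-2,3-dihydro-4H-chromen-4-one
Conditions: 3 M aq. HCl, MeOH, 45 °C
Reagents that add atoms: none
Why: Acid-catalysed acetal cleavage should remove the three methoxymethyl groups and hydrolyse the tertiary mixed ketal at O3, dilute methanolic HCl at moderate temperature being the usual way to unmask geranylated flavanones without closing the chain onto the ortho phenol.

**Compound list**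

1 | 4-hydroxybenzaldehyde | O=Cc1ccc(O)cc1 | starting material
2 | geranyl bromide, (2E)-1-bromo-3,7-dimethylocta-2,6-diene | CC(C)=CCC/C(C)=C/CBr | starting material
3 | 3-[(2E)-3,7-dimethylocta-2,6-dien-1-yl]-4-hydroxybenzaldehyde | CC(C)=CCC/C(C)=C/Cc1cc(C=O)ccc1O | intermediate
4 | 3-[(2E)-3,7-dimethylocta-2,6-dien-1-yl]-4-(methoxymethoxy)benzaldehyde | CC(C)=CCC/C(C)=C/Cc1cc(C=O)ccc1OCOC | intermediate
5 | 2-methylresorcinol (2-methylbenzene-1,3-diol) | Cc1c(O)cccc1O | starting material
6 | 1,3-bis(methoxymethoxy)-2-methylbenzene | COCOc1cccc(OCOC)c1C | intermediate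
7 | 2-[3,5-bis(methoxymethoxy)-4-methylphenyl]-4,4,5,5-tetramethyl-1,3,2-dioxaborolane | COCOc1cc(B2OC(C)(C)C(C)(C)O2)cc(OCOC)c1C | intermediate (not isolated)
8 | 3,5-bis(methoxymethoxy)-4-methylphenol | COCOc1cc(O)cc(OCOC)c1C | intermediate
9 | 2-bromo-3,5-bis(methoxymethoxy)-4-methylphenol | COCOc1cc(O)c(Br)c(OCOC)c1C | intermediate
10 | [2-bromo-3,5-bis(methoxymethoxy)-4-methylphenoxy]trimethylsilane | COCOc1cc(O[Si](C)(C)C)c(Br)c(OCOC)c1C | intermediate (not isolated)
11 | lithium 3,5-bis(methoxymethoxy)-4-methyl-2-(trimethylsilyl)phenoxide | COCOc1cc([O-])c([Si](C)(C)C)c(OCOC)c1C.[Li+] | intermediate (not isolated)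
12 | 3,5-bis(methoxymethoxy)-4-methyl-2-(trimethylsilyl)phenyl trifluoromethanesulfonate | COCOc1cc(OS(=O)(=O)C(F)(F)F)c([Si](C)(C)C)c(OCOC)c1C | intermediate
13 | (5S,6S)-5,6-dimethoxy-5,6-dimethyl-1,4-dioxan-2-one | O=C1CO[C@](C)(OC)[C@@](C)(OC)O1 | starting material
14 | lithium alkoxide of the anti aldol adduct: lithium (R)-[(3R,5S,6S)-5,6-dimethoxy-5,6-dimethyl-2-oxo-1,4-dioxan-3-yl]{3-geranyl-4-(methoxymethoxy)phenyl}methanolate | CC(C)=CCC/C(C)=C/Cc1cc([C@@H]([O-])[C@H]2O[C@](C)(OC)[C@@](C)(OC)OC2=O)ccc1OCOC.[Li+] | intermediate (not isolated)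
15 | (3R,5S,6S)-3-[(R)-{3-geranyl-4-(methoxymethoxy)phenyl}(trimethylsilyloxy)methyl]-5,6-dimethoxy-5,6-dimethyl-1,4-dioxan-2-one | CC(C)=CCC/C(C)=C/Cc1cc([C@@H](O[Si](C)(C)C)[C@H]2O[C@](C)(OC)[C@@](C)(OC)OC2=O)ccc1OCOC | intermediate
16 | 3,5-bis(methoxymethoxy)-4-methylbenzyne (1,2-didehydro arene; triple bond between the former triflate and silyl carbons) | C1#CC(OCOC)=C(C)C(OCOC)=C1 | intermediate (not isolated)
17 | ring-opened cesium hemiketal alkoxide: 18 in which the side-chain ketone is still C(CH3)(OCH3)–O− Cs+, both former dioxane carbons keeping their configuration | CC(C)=CCC/C(C)=C/Cc1cc([C@H]2Oc3cc(OCOC)c(C)c(OCOC)c3C(=O)[C@@H]2O[C@](C)(OC)[C@@](C)(OC)[O-])ccc1OCOC.[Cs+] | intermediate (not isolated)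
18 | (2R,3R)-2-{3-geranyl-4-(methoxymethoxy)phenyl}-3-{[(2S)-2-methoxy-3-oxobutan-2-yl]oxy}-5,7-bis(methoxymethoxy)-6-methyl-2,3-dihydro-4H-chromen-4-one | CC(C)=CCC/C(C)=C/Cc1cc([C@H]2Oc3cc(OCOC)c(C)c(OCOC)c3C(=O)[C@@H]2O[C@](C)(OC)C(C)=O)ccc1OCOC | intermediate
19 | (2R,3R)-2-{3-[(2E)-3,7-dimethylocta-2,6-dien-1-yl]-4-hydroxyphenyl}-3,5,7-trihydroxy-6-methyl-2,3-dihydro-4H-chromen-4-one | CC(C)=CCC/C(C)=C/Cc1cc([C@H]2Oc3cc(O)c(C)c(O)c3C(=O)[C@@H]2O)ccc1O | target

**Count**

Total: 9 steps. Longest linear sequence: 6 steps (5 → 6 → 8 → 9 → 12 → 18 → 19, steps 3, 4, 5, 6, 8, 9).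

**Steps most likely to fail**

Step 8 (Proposed new method). What may go wrong: the aryl anion may be protonated before it reaches the lactone carbonyl, so that only O-arylation occurs; the unmasked alkoxide may undergo retro-aldol cleavage before an aryne is at hand; or the methoxide released may open ring C of the product.
Fallback, known chemistry only, setting out from bromophenol 9 and aldehyde 4 and coming back at target 19:
- The sodium phenoxide of 9 (NaH) would undergo bromine–lithium exchange (n-BuLi, THF, −78 °C) and acetylation with N-methoxy-N-methylacetamide to give acetophenone F1, in which only the oxygen that becomes O1 is free.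
- Allyl bromide and K2CO3 in DMF would give allyl ether F2.
- Claisen–Schmidt condensation with 4 (KOH, EtOH) would give E-chalcone F3.
- Julia–Colonna epoxidation (poly-L-leucine, urea–hydrogen peroxide, DBU, THF) attacks only the enone and would give the (2R,3S)-epoxy ketone F4.
- Removal of the allyl group (Pd(PPh3)4, morpholine, THF) would free phenol F5 (not isolated), which should open the oxirane at the benzylic carbon with inversion to give hydroxyflavanone F6.
- The conditions of step 9 would then give 19.

Step 7. What may go wrong: reversible aldol addition while the aldolate waits for silylation may erode the anti relationship, or facial control by the diacetal may be incomplete for this hindered aldehyde.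
Fallback, setting out from 4 and 13 and coming back at 15:
- The aldolate would be quenched with acetic acid at −78 °C and the product isolated as alcohol F7, whatever its purity at the carbinol carbon.
- Dess–Martin periodinane would give keto lactone F8, whose C3 substituent is held equatorial by the diacetal.
- Noyori transfer hydrogenation (RuCl(p-cymene)[(S,S)-TsDPEN], HCO2H/Et3N), expected by the aryl/alkyl model to deliver the (R)-carbinol, would then set this centre under catalyst control and return alcohol F7 as one isomer.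
- Me3SiCl and imidazole would give 15.

Step 9. What may go wrong: once the ring B phenol is free, acid may close the geranyl chain onto it (chroman formation) or hydrate the trisubstituted alkenes before the last acetal has gone.
Fallback, setting out from phenol 3 and coming back at target 19:
- Allyl bromide and K2CO3 would give aldehyde F9.
- The operations of step 7 would give, through lithium aldolate F10 (not isolated), silyl ether F11.
- The operations of step 8 with 12 would give, through aryne 16 and hemiketal alkoxide F12 (not isolated), ketal F13.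
- The acid of step 9 would then meet a ring B oxygen that is still capped, so only the two methoxymethyl groups and the ketal fall, giving allyl ether F14.
- The allyl group would be removed last under neutral conditions (Pd(PPh3)4, morpholine, THF) to give 19.

**Further compounds**

F1 | step 8 | 1-[6-hydroxy-2,4-bis(methoxymethoxy)-3-methylphenyl]ethanone | CC(=O)c1c(O)cc(OCOC)c(C)c1OCOC
F2 | step 8 | 1-[2,4-bis(methoxymethoxy)-3-methyl-6-(prop-2-en-1-yloxy)phenyl]ethanone | CC(=O)c1c(OCC=C)cc(OCOC)c(C)c1OCOC
F3 | step 8 | (2E)-1-[2,4-bis(methoxymethoxy)-3-methyl-6-(prop-2-en-1-yloxy)phenyl]-3-{3-geranyl-4-(methoxymethoxy)phenyl}prop-2-en-1-one | CC(C)=CCC/C(C)=C/Cc1cc(/C=C/C(=O)c2c(OCC=C)cc(OCOC)c(C)c2OCOC)ccc1OCOC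
F4 | step 8 | [2,4-bis(methoxymethoxy)-3-methyl-6-(prop-2-en-1-yloxy)phenyl][(2R,3S)-3-{3-geranyl-4-(methoxymethoxy)phenyl}oxiran-2-yl]methanone | CC(C)=CCC/C(C)=C/Cc1cc([C@@H]2O[C@H]2C(=O)c2c(OCC=C)cc(OCOC)c(C)c2OCOC)ccc1OCOC
F5 | step 8 | [(2R,3S)-3-{3-geranyl-4-(methoxymethoxy)phenyl}oxiran-2-yl][6-hydroxy-2,4-bis(methoxymethoxy)-3-methylphenyl]methanone | CC(C)=CCC/C(C)=C/Cc1cc([C@@H]2O[C@H]2C(=O)c2c(O)cc(OCOC)c(C)c2OCOC)ccc1OCOC
F6 | step 8 | (2R,3R)-2-{3-geranyl-4-(methoxymethoxy)phenyl}-3-hydroxy-5,7-bis(methoxymethoxy)-6-methyl-2,3-dihydro-4H-chromen-4-one | CC(C)=CCC/C(C)=C/Cc1cc([C@H]2Oc3cc(OCOC)c(C)c(OCOC)c3C(=O)[C@@H]2O)ccc1OCOC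
F7 | step 7 | (3R,5S,6S)-3-[(R)-{3-geranyl-4-(methoxymethoxy)phenyl}(hydroxy)methyl]-5,6-dimethoxy-5,6-dimethyl-1,4-dioxan-2-one | CC(C)=CCC/C(C)=C/Cc1cc([C@@H](O)[C@H]2O[C@](C)(OC)[C@@](C)(OC)OC2=O)ccc1OCOC
F8 | step 7 | (3R,5S,6S)-3-{3-geranyl-4-(methoxymethoxy)benzoyl}-5,6-dimethoxy-5,6-dimethyl-1,4-dioxan-2-one | CC(C)=CCC/C(C)=C/Cc1cc(C(=O)[C@H]2O[C@](C)(OC)[C@@](C)(OC)OC2=O)ccc1OCOC
F9 | step 9 | 3-[(2E)-3,7-dimethylocta-2,6-dien-1-yl]-4-(prop-2-en-1-yloxy)benzaldehyde | CC(C)=CCC/C(C)=C/Cc1cc(C=O)ccc1OCC=C
F10 | step 9 | lithium (R)-[(3R,5S,6S)-5,6-dimethoxy-5,6-dimethyl-2-oxo-1,4-dioxan-3-yl]{3-geranyl-4-(prop-2-en-1-yloxy)phenyl}methanolate | CC(C)=CCC/C(C)=C/Cc1cc([C@@H]([O-])[C@H]2O[C@](C)(OC)[C@@](C)(OC)OC2=O)ccc1OCC=C.[Li+]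
F11 | step 9 | (3R,5S,6S)-3-[(R)-{3-geranyl-4-(prop-2-en-1-yloxy)phenyl}(trimethylsilyloxy)methyl]-5,6-dimethoxy-5,6-dimethyl-1,4-dioxan-2-one | CC(C)=CCC/C(C)=C/Cc1cc([C@@H](O[Si](C)(C)C)[C@H]2O[C@](C)(OC)[C@@](C)(OC)OC2=O)ccc1OCC=C
F12 | step 9 | ring-opened cesium hemiketal alkoxide corresponding to 17 with prop-2-en-1-yloxy in place of the ring B methoxymethoxy group | CC(C)=CCC/C(C)=C/Cc1cc([C@H]2Oc3cc(OCOC)c(C)c(OCOC)c3C(=O)[C@@H]2O[C@](C)(OC)[C@@](C)(OC)[O-])ccc1OCC=C.[Cs+]
F13 | step 9 | (2R,3R)-2-{3-geranyl-4-(prop-2-en-1-yloxy)phenyl}-3-{[(2S)-2-methoxy-3-oxobutan-2-yl]oxy}-5,7-bis(methoxymethoxy)-6-methyl-2,3-dihydro-4H-chromen-4-one | CC(C)=CCC/C(C)=C/Cc1cc([C@H]2Oc3cc(OCOC)c(C)c(OCOC)c3C(=O)[C@@H]2O[C@](C)(OC)C(C)=O)ccc1OCC=C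
F14 | step 9 | (2R,3R)-2-{3-geranyl-4-(prop-2-en-1-yloxy)phenyl}-3,5,7-trihydroxy-6-methyl-2,3-dihydro-4H-chromen-4-one | CC(C)=CCC/C(C)=C/Cc1cc([C@H]2Oc3cc(O)c(C)c(O)c3C(=O)[C@@H]2O)ccc1OCC=C
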